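The cyclohexene ring carries the array C1(O)–C2(CH3)=C3H, with quaternary C5 flanked by the C4 and C6 methylenes. Everything rests on inserting C2 with its methyl group between the carbonyl carbon and the α-carbon of a cyclopentanone: chloro(methyl)carbene adds to a regio-defined cyclopentanone silyl enol ether that already holds both vicinal quaternary centres, and electrocyclic opening of the chlorocyclopropane gives the 2-methylcyclohex-2-enone in one operation. The quaternary centres come from a copper-catalysed etherification and chair Claisen rearrangement with chirality transfer from a lactate-derived allylic alcohol; the caffeate is attached by Mitsunobu inversion.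

Key step: step 12

Remark: ring locants used below are C1 (ester carbon), C2 (methyl-bearing olefinic carbon), C3 (olefinic CH), C4 (CH2), C5 (quaternary carbon) and C6 (CH2); the drawn configuration places the ester oxygen cis to the cyclopentyl group and trans to the C5 methyl group.

Step 1
Reactants: 1 methyl (2R)-2-hydroxypropanoate (methyl (R)-lactate)
Product: 2 methyl (2R)-2-[(tert-butyldimethylsilyl)oxy]propanoate
Conditions: TBSCl, imidazole, DMF, 0 °C → rt
Reagents that add atoms: tert-butyldimethylsilyl chloride, CC(C)(C)[Si](C)(C)Cl
Why: Imidazole-promoted O-silylation of a secondary alcohol (silyl ether protection) that does not touch the stereocentre.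

Step 2
Reactants: 2 methyl (2R)-2-[(tert-butyldimethylsilyl)oxy]propanoate; 3 2-(triphenyl-λ5-phosphanylidene)propanal
Product: 5 (2E,4R)-4-[(tert-butyldimethylsilyl)oxy]-2-methylpent-2-enal, via silyloxy aldehyde 4 (not isolated)
Conditions: i-Bu2AlH, CH2Cl2, −78 °C; aqueous work-up, crude aldehyde; then 3, toluene, 80 °C
Reagents that add atoms: none
Why: Low-temperature i-Bu2AlH reduction stops at the aluminium hemiacetal, and the crude α-silyloxy aldehyde, used at once under non-basic conditions so that its stereocentre is kept, should undergo an E-selective Wittig olefination with the stabilised formyl ylide.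

Step 3
Reactants: 5 (2E,4R)-4-[(tert-butyldimethylsilyl)oxy]-2-methylpent-2-enal
Product: 6 tert-butyl{[(2R,3E)-5,5-dimethoxy-4-methylpent-3-en-2-yl]oxy}dimethylsilane
Conditions: HC(OMe)3, MeOH, PPTS (cat.), rt
Reagents that add atoms: trimethyl orthoformate, COC(OC)OC; methanol, CO
Why: Acid-catalysed acetalisation with the orthoformate as water scavenger masks the enal, while the silyl ether survives and keeps the γ-oxygen from cyclising onto the oxocarbenium ion.

Step 4
Reactants: 6 tert-butyl{[(2R,3E)-5,5-dimethoxy-4-methylpent-3-en-2-yl]oxy}dimethylsilane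
Product: 7 (2R,3E)-5,5-dimethoxy-4-methylpent-3-en-2-ol
Conditions: Bu4NF, THF, 0 °C → rt
Reagents that add atoms: none
Why: Fluoride-induced desilylation under non-acidic conditions should free the allylic alcohol without ionising the acetal or the allylic C–O bond.

Step 5
Reactants: 8 1,2-dibromocyclopentene
Product: 10 1-bromo-2-methylcyclopentene, via (2-bromocyclopent-1-en-1-yl)lithium 9 (not isolated)
Conditions: n-BuLi (1.0 equiv), THF, −78 °C; then MeI, −78 °C → rt
Reagents that add atoms: iodomethane, CI
Why: Bromine–lithium exchange of one vinylic bromide at −78 °C, where β-elimination to cyclopentyne is slow, followed by alkylation of the vinyllithium with iodomethane.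

Step 6
Reactants: 10 1-bromo-2-methylcyclopentene
Product: 12 1-iodo-2-methylcyclopentene, via (2-methylcyclopent-1-en-1-yl)lithium 11 (not isolated)
Conditions: t-BuLi (2.0 equiv), Et2O, −78 °C; then I2, −78 °C → rt
Reagents that add atoms: iodine, II
Why: Halogen–lithium exchange with two equivalents of t-BuLi and iodinolysis of the vinyllithium should give the more reactive vinyl iodide needed for the copper-catalysed coupling.

Step 7
Reactants: 7 (2R,3E)-5,5-dimethoxy-4-methylpent-3-en-2-ol; 12 1-iodo-2-methylcyclopentene
Product: 14 (2R)-2-[(2S,3E)-1,1-dimethoxy-2-methylpent-3-en-2-yl]-2-methylcyclopentan-1-one, via allyl vinyl ether 13 (not isolated)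
Conditions: CuI (10 mol %), 3,4,7,8-tetramethyl-1,10-phenanthroline (20 mol %), Cs2CO3, o-xylene, 120 → 140 °C, sealed vessel, 12 in excess
Reagents that add atoms: none
Why: An Ullmann-type copper-catalysed C–O coupling should give the allyl vinyl ether, which undergoes Claisen rearrangement in the same pot through a chair transition state with the carbinol methyl equatorial and both olefinic methyl groups axial, so that the (R)-carbinol centre and the E-alkene set both new quaternary centres in the required relative and absolute sense and the new alkene is E.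

Step 8
Reactants: 14 (2R)-2-[(2S,3E)-1,1-dimethoxy-2-methylpent-3-en-2-yl]-2-methylcyclopentan-1-one
Product: 15 (1S)-1-[(2S,3E)-1,1-dimethoxy-2-methylpent-3-en-2-yl]-1-methyl-2-methylidenecyclopentane
Conditions: Ph3PCH3Br, KOt-Bu, toluene, 100 °C
Reagents that add atoms: methyltriphenylphosphonium bromide, C[P+](c1ccccc1)(c1ccccc1)c1ccccc1.[Br-]
Why: Wittig methylenation with excess ylide at elevated temperature should convert the hindered ketone, which has no epimerisable α-centre on the quaternary side, while acetal and propenyl group are inert.

Step 9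
Reactants: 15 (1S)-1-[(2S,3E)-1,1-dimethoxy-2-methylpent-3-en-2-yl]-1-methyl-2-methylidenecyclopentane
Product: 17 (2S)-2-methyl-2-[(1S)-1-methyl-2-methylidenecyclopentyl]-4-oxopentanal, via keto acetal 16 (not isolated)
Conditions: Pd(OAc)2 (10 mol %), 1,4-benzoquinone, aq. HBF4, DMA–MeCN–H2O, rt; then 1 M HCl, THF, rt
Reagents that add atoms: water, O
Why: In this Tsuji–Wacker oxidation of the internal E-alkene water should attack the methyl-bearing carbon remote from the quaternary centre to give the methyl ketone, the 1,1-disubstituted methylidene group being a poor substrate for divalent palladium, and the aqueous acid then cleaves the congested acetal to the aldehyde.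

Step 10
Reactants: 17 (2S)-2-methyl-2-[(1S)-1-methyl-2-methylidenecyclopentyl]-4-oxopentanal
Product: 18 (4R)-4-methyl-4-[(1S)-1-methyl-2-methylidenecyclopentyl]cyclopent-2-en-1-one
Conditions: KOH, MeOH, rt → 50 °C
Reagents that add atoms: none
Why: Intramolecular aldol condensation in which only the methyl-side enolate can reach the non-enolisable aldehyde through a five-membered ring, dehydration making the cyclopentenone irreversibly.

Step 11
Reactants: 18 (4R)-4-methyl-4-[(1S)-1-methyl-2-methylidenecyclopentyl]cyclopent-2-en-1-one
Product: 19 dimethyl({(4S)-4-methyl-4-[(1S)-1-methyl-2-methylidenecyclopentyl]cyclopent-1-en-1-yl}oxy)phenylsilane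
Conditions: [(Ph3P)CuH]6 (3 mol %), PhMe2SiH, toluene, rt
Reagents that add atoms: dimethylphenylsilane, C[SiH](C)c1ccccc1
Why: Copper hydride-catalysed 1,4-hydrosilylation delivers hydride to the β-carbon and silicon to oxygen, which fixes the enol ether double bond on the side remote from the quaternary carbon and leaves isolated alkenes alone.

Step 12
Reactants: 19 dimethyl({(4S)-4-methyl-4-[(1S)-1-methyl-2-methylidenecyclopentyl]cyclopent-1-en-1-yl}oxy)phenylsilane
Product: 21 (5S)-2,5-dimethyl-5-[(1S)-1-methyl-2-methylidenecyclopentyl]cyclohex-2-en-1-one, via chlorocyclopropane 20 (not isolated)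
Conditions: CH3CHCl2, n-BuLi (slow addition, about 1.5 equiv), Et2O, −35 °C; then toluene, Et3N, 110 °C
Reagents that add atoms: 1,1-dichloroethane, CC(Cl)Cl
Why: Deprotonation of 1,1-dichloroethane gives CH3CCl2Li, which loses LiCl and transfers chloro(methyl)carbene to the electron-rich enol ether double bond; on heating, the chloride cis to the five-membered ring departs while the cyclopropane opens in a disrotatory two-electron electrocyclic process that breaks the bond shared by the three- and five-membered rings, and the 2-silyloxyallyl cation formed loses the silyl group to chloride. The closest known reaction type is the one-carbon ring expansion of ketone silyl enol ethers to 2-substituted cycloalk-2-enones through halocarbene adducts. The cyclopropane is closed by a concerted [2+1] cheletropic addition, whereas the six-membered ring is not closed by a new bond but results from scission of the zero-atom bridge of the bicyclo[3.1.0]hexane, so that the carbene carbon with its methyl group ends up between the carbonyl carbon and the former α-carbon. No new stereocentre survives the step, since the three cyclopropane centres are destroyed on opening and the two quaternary centres are spectators. The step needs regioselectivity, fixed by the position of the enol ether double bond set in step 11, chemoselectivity over the methylidene group, which rests on the higher nucleophilicity of the silyl enol ether, the neopentyl shielding of the exocyclic alkene and the limited amount of carbenoid, and the endo-chloride geometry for concerted opening, the exo-chloride epimer being driven through the oxygen-stabilised cation at 110 °C.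

Step 13
Reactants: 21 (5S)-2,5-dimethyl-5-[(1S)-1-methyl-2-methylidenecyclopentyl]cyclohex-2-en-1-one
Product: 22 (1R,5S)-2,5-dimethyl-5-[(1S)-1-methyl-2-methylidenecyclopentyl]cyclohex-2-en-1-ol
Conditions: (S)-2-methyl-CBS-oxazaborolidine (20 mol %), catecholborane, toluene, −78 °C
Reagents that add atoms: none
Why: In this Corey–Bakshi–Shibata reduction the (S)-catalyst, with the α-methylvinyl side as the large group, should deliver hydride to the carbonyl face anti to the pseudoaxial C5 methyl group, so catalyst and substrate bias reinforce each other to give the (1R)-alcohol with hydroxyl cis to that methyl group, and catecholborane at −78 °C leaves the alkenes alone.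

Step 14
Reactants: 22 (1R,5S)-2,5-dimethyl-5-[(1S)-1-methyl-2-methylidenecyclopentyl]cyclohex-2-en-1-ol; 23 (2E)-3-(3,4-dihydroxyphenyl)prop-2-enoic acid (caffeic acid)
Product: 24 (1S,5S)-2,5-dimethyl-5-[(1S)-1-methyl-2-methylidenecyclopentyl]cyclohex-2-en-1-yl (2E)-3-(3,4-dihydroxyphenyl)prop-2-enoate
Conditions: PPh3, DIAD, THF, 0 °C → rt
Reagents that add atoms: none
Why: Mitsunobu esterification with SN2 inversion at the allylic carbinol, in which the carboxylic acid is far more acidic than the catechol hydroxyls and so should be the only effective pronucleophile, attacking the face anti to the pseudoaxial methyl group to give the (1S)-ester.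

Compound list
1 | methyl (2R)-2-hydroxypropanoate | C[C@@H](O)C(=O)OC | starting material
2 | methyl (2R)-2-[(tert-butyldimethylsilyl)oxy]propanoate | C[C@@H](O[Si](C)(C)C(C)(C)C)C(=O)OC | intermediate
3 | 2-(triphenyl-λ5-phosphanylidene)propanal | CC(C=O)=P(c1ccccc1)(c1ccccc1)c1ccccc1 | starting material
4 | (2R)-2-[(tert-butyldimethylsilyl)oxy]propanal | C[C@@H](O[Si](C)(C)C(C)(C)C)C=O | intermediate
5 | (2E,4R)-4-[(tert-butyldimethylsilyl)oxy]-2-methylpent-2-enal | C[C@@H](O[Si](C)(C)C(C)(C)C)/C=C(\C)C=O | intermediate
6 | tert-butyl{[(2R,3E)-5,5-dimethoxy-4-methylpent-3-en-2-yl]oxy}dimethylsilane | C[C@@H](O[Si](C)(C)C(C)(C)C)/C=C(\C)C(OC)OC | intermediate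
7 | (2R,3E)-5,5-dimethoxy-4-methylpent-3-en-2-ol | C[C@@H](O)/C=C(\C)C(OC)OC | intermediate
8 | 1,2-dibromocyclopentene | BrC1=C(Br)CCC1 | starting material
9 | (2-bromocyclopent-1-en-1-yl)lithium | [Li]C1=C(Br)CCC1 | intermediate
10 | 1-bromo-2-methylcyclopentene | CC1=C(Br)CCC1 | intermediate
11 | (2-methylcyclopent-1-en-1-yl)lithium | [Li]C1=C(C)CCC1 | intermediate
12 | 1-iodo-2-methylcyclopentene | CC1=C(I)CCC1 | intermediate
13 | 1-{[(2R,3E)-5,5-dimethoxy-4-methylpent-3-en-2-yl]oxy}-2-methylcyclopent-1-ene | CC1=C(O[C@H](C)/C=C(\C)C(OC)OC)CCC1 | intermediate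
14 | (2R)-2-[(2S,3E)-1,1-dimethoxy-2-methylpent-3-en-2-yl]-2-methylcyclopentan-1-one | O=C1CCC[C@]1(C)[C@](C)(/C=C/C)C(OC)OC | intermediate
15 | (1S)-1-[(2S,3E)-1,1-dimethoxy-2-methylpent-3-en-2-yl]-1-methyl-2-methylidenecyclopentane | C=C1CCC[C@]1(C)[C@](C)(/C=C/C)C(OC)OC | intermediate
16 | (4S)-5,5-dimethoxy-4-methyl-4-[(1S)-1-methyl-2-methylidenecyclopentyl]pentan-2-one | C=C1CCC[C@]1(C)[C@](C)(CC(C)=O)C(OC)OC | intermediate
17 | (2S)-2-methyl-2-[(1S)-1-methyl-2-methylidenecyclopentyl]-4-oxopentanal | C=C1CCC[C@]1(C)[C@](C)(CC(C)=O)C=O | intermediate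
18 | (4R)-4-methyl-4-[(1S)-1-methyl-2-methylidenecyclopentyl]cyclopent-2-en-1-one | C=C1CCC[C@]1(C)[C@@]1(C)C=CC(=O)C1 | intermediate
19 | dimethyl({(4S)-4-methyl-4-[(1S)-1-methyl-2-methylidenecyclopentyl]cyclopent-1-en-1-yl}oxy)phenylsilane | C=C1CCC[C@]1(C)[C@@]1(C)CC=C(O[Si](C)(C)c2ccccc2)C1 | intermediate
20 | {[6-chloro-3,6-dimethyl-3-[(1S)-1-methyl-2-methylidenecyclopentyl]bicyclo[3.1.0]hexan-1-yl]oxy}dimethylphenylsilane, quaternary C3 as in 19, mixture of cyclopropane diastereomers | C=C1CCC[C@]1(C)[C@@]1(C)CC2C(C)(Cl)C2(O[Si](C)(C)c3ccccc3)C1 | intermediate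
21 | (5S)-2,5-dimethyl-5-[(1S)-1-methyl-2-methylidenecyclopentyl]cyclohex-2-en-1-one | C=C1CCC[C@]1(C)[C@@]1(C)CC=C(C)C(=O)C1 | intermediate
22 | (1R,5S)-2,5-dimethyl-5-[(1S)-1-methyl-2-methylidenecyclopentyl]cyclohex-2-en-1-ol | C=C1CCC[C@]1(C)[C@@]1(C)CC=C(C)[C@H](O)C1 | intermediate
23 | (2E)-3-(3,4-dihydroxyphenyl)prop-2-enoic acid | O=C(O)/C=C/c1ccc(O)c(O)c1 | starting material
24 | (1S,5S)-2,5-dimethyl-5-[(1S)-1-methyl-2-methylidenecyclopentyl]cyclohex-2-en-1-yl (2E)-3-(3,4-dihydroxyphenyl)prop-2-enoate | C=C1CCC[C@]1(C)[C@@]1(C)CC=C(C)[C@@H](OC(=O)/C=C/c2ccc(O)c(O)c2)C1 | target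

Total step count: 14. Longest linear sequence: 12 steps (steps 1 to 4, then 7 to 14); steps 5 and 6 form the short branch.

Steps most likely to fail

Step 7. The fully substituted vinylic carbon and the hindered secondary alkoxide may couple so slowly that hydrodehalogenation of the iodide or redox isomerisation of the allylic alcohol takes over, and the ether may fragment by a retro-ene path at the temperature the rearrangement needs. The fallback sets out from bromide 10 (alcohol 7 is used as before) and comes back at ketone 14. Bromide 10 is lithiated with t-BuLi, borylated with B(OMe)3 and treated with aqueous KHF2 to give potassium trifluoro(2-methylcyclopent-1-en-1-yl)borate F1. A Chan–Lam oxidative etherification of 7 with F1 (Cu(OAc)2 cat., DMAP, 4 Å sieves, O2, CH2Cl2, rt) should give ether 13, which is now isolated. Heating 13 in toluene at 130 °C then carries out the Claisen rearrangement to 14 without base or copper present.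

Step 12. n-BuLi may attack silicon and destroy the regio-defined enol ether, the exo-chloride epimer of the adduct may fail to ionise, and the carbenoid may also add to the methylidene group if used in larger excess. The fallback sets out from silyl enol ether 19 and comes back at enone 21. Dibromocarbene from CHBr3 and KOt-Bu (pentane, −20 °C → rt) should give the dibromocyclopropane adduct F2. F2 always holds a bromide cis to the five-membered ring and should open at or below room temperature to (5S)-2-bromo-5-methyl-5-[(1S)-1-methyl-2-methylidenecyclopentyl]cyclohex-2-en-1-one F3, still a one-carbon ring expansion. Stille methylation of F3 with Me4Sn (Pd(PPh3)4, zerovalent palladium, CuI, DMF, 60 °C) then gives 21.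

Step 14. The pseudoaxial oxyphosphonium ion may undergo E2 elimination to the cyclohexadiene, and O-alkylation of the catechol or SN2′ attack may compete with direct displacement. The fallback sets out from enone 21 and comes back at target 24. Reduction with (R)-2-methyl-CBS-oxazaborolidine and catecholborane (toluene, −78 °C) under catalyst control should give (1S,5S)-2,5-dimethyl-5-[(1S)-1-methyl-2-methylidenecyclopentyl]cyclohex-2-en-1-ol F4, the minor epimer being removed by chromatography. Heating F4 with 2,2-dimethyl-1,3-dioxane-4,6-dione in toluene at 100 °C acylates the alcohol with retention to the malonic half ester F5. Knoevenagel–Doebner condensation of F5 with 3,4-dihydroxybenzaldehyde (pyridine, piperidine cat., 50 °C) then forms the E-cinnamate with loss of carbon dioxide and gives 24 without inversion or protecting groups.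

Further compounds
F1 | step 7 | potassium trifluoro(2-methylcyclopent-1-en-1-yl)borate | CC1=C([B-](F)(F)F)CCC1.[K+]
F2 | step 12 | {[6,6-dibromo-3-methyl-3-[(1S)-1-methyl-2-methylidenecyclopentyl]bicyclo[3.1.0]hexan-1-yl]oxy}dimethylphenylsilane, quaternary C3 as in 19 | C=C1CCC[C@]1(C)[C@@]1(C)CC2C(Br)(Br)C2(O[Si](C)(C)c3ccccc3)C1
F3 | step 12 | (5S)-2-bromo-5-methyl-5-[(1S)-1-methyl-2-methylidenecyclopentyl]cyclohex-2-en-1-one | C=C1CCC[C@]1(C)[C@@]1(C)CC=C(Br)C(=O)C1
F4 | step 14 | (1S,5S)-2,5-dimethyl-5-[(1S)-1-methyl-2-methylidenecyclopentyl]cyclohex-2-en-1-ol | C=C1CCC[C@]1(C)[C@@]1(C)CC=C(C)[C@@H](O)C1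
F5 | step 14 | 3-{[(1S,5S)-2,5-dimethyl-5-[(1S)-1-methyl-2-methylidenecyclopentyl]cyclohex-2-en-1-yl]oxy}-3-oxopropanoic acid | C=C1CCC[C@]1(C)[C@@]1(C)CC=C(C)[C@@H](OC(=O)CC(=O)O)C1
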